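**Strategy.** Ring B (C5–C10, labdane numbering) is read as a cyclohexene. The oxygen-bearing C6 and its neighbour C5 become an (E)-enone dienophile (acetyl on C6, later turned into C6–O by Baeyer–Villiger oxidation), and C7–C10 become a diene whose C8 carries a CH2SiMe3 arm. Both are joined by the C1–C4 chain in an open-chain triene that already holds the C13 carbinol from (R)-linalool. A catalytic enantioselective intramolecular Diels–Alder reaction closes rings A and B at once, forming C5–C10 and C6–C7 and setting C5, C6 and C10. Protodesilylation then moves the alkene to C8=C17 and sets C9; epoxidation and hydride opening give the 8α-carbinol.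

Key step: step 10

Assumption: on the s-trans methyl ketone the oxazaborolidinium salt has to leave the C6 Si face open (α-C–H···O binding model); the enantiomer of the salt is chosen so that 16 is formed.

Step 1
Reactants: 1 (R)-(−)-linalool
Product: 2 (5R)-5-ethenyl-5-methyloxolan-2-ol (lactol, anomer mixture)
Conditions: O3, CH2Cl2/MeOH, −78 °C; then Me2S, −78 °C to rt
Reagents that add atoms: ozone, O=[O+][O-]
Why: Ozonolysis with reductive work-up should cleave only the electron-rich trisubstituted alkene, the vinyl group being far less reactive, and the 4-hydroxy aldehyde closes to the lactol while the C13 centre is carried over unchanged from the chiral pool.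

Step 2
Reactants: 2 lactol
Product: 4 (3R)-5-iodo-3-methylpent-1-en-3-ol, via iodo formate 3 (not isolated)
Conditions: PhI(OAc)2, I2, CH2Cl2, hν (visible), rt; then K2CO3, MeOH, 0 °C
Reagents that add atoms: iodine, II
Why: An alkoxy-radical β-fragmentation (hypoiodite reaction) of the lactol should break the anomeric C–C bond, iodine capturing the primary radical one carbon shorter while the ring oxygen leaves as a formate that mild methanolysis removes without touching the stereocentre.

Step 3
Reactants: 4 iodo alcohol
Product: 5 triethyl{[(3R)-5-iodo-3-methylpent-1-en-3-yl]oxy}silane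
Conditions: Et3SiOTf, 2,6-lutidine, CH2Cl2, −78 to 0 °C
Reagents that add atoms: triethylsilyl triflate, CC[Si](CC)(CC)OS(=O)(=O)C(F)(F)F
Why: Silylation with the silyl triflate is the standard way to protect a hindered tertiary alcohol, and the primary iodide is inert to these conditions.

Step 4
Reactants: 5 iodide; 6 methyl acetoacetate
Product: 7 methyl (5R)-2-acetyl-5-methyl-5-(triethylsilyloxy)hept-6-enoate (C2 epimers)
Conditions: K2CO3, acetone, reflux
Reagents that add atoms: none
Why: Acetoacetic ester alkylation (SN2 of the stabilised enolate on an unhindered primary iodide) should join C9 to C11, the new C2 centre being irrelevant because it becomes sp2 in the next step.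

Step 5
Reactants: 7 keto ester
Product: 8 methyl (2E)-2-[(3R)-3-methyl-3-(triethylsilyloxy)pent-4-en-1-yl]-3-(trifluoromethylsulfonyloxy)but-2-enoate
Conditions: Tf2O, aq. Me4NOH, toluene, 0 °C
Reagents that add atoms: triflic anhydride, O=S(=O)(OS(=O)(=O)C(F)(F)F)C(F)(F)F
Why: O-triflation of the β-keto ester enolate under non-chelating biphasic conditions (ammonium counter-ion) should favour the (E)-enol triflate, with the triflate trans to the ester, which fixes the later diene geometry.

Step 6
Reactants: 8 enol triflate; 9 2,2-dimethylpent-4-en-1-ol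
Product: 11 methyl (2E)-8-hydroxy-3,7,7-trimethyl-2-[(3R)-3-methyl-3-(triethylsilyloxy)pent-4-en-1-yl]oct-2-enoate, via alkylborane 10 (not isolated)
Conditions: 9, 9-BBN (2.2 equiv), THF, rt; then 8, Pd(dppf)Cl2 (cat.), aq. K3PO4, DMF, 50 °C
Reagents that add atoms: none
Why: Anti-Markovnikov hydroboration of the terminal alkene and B-alkyl Suzuki–Miyaura coupling with the electron-poor enol triflate should proceed with retention of alkene geometry, the hydroxyl being carried as its borinate and freed on basic work-up.

Step 7
Reactants: 11 enoate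
Product: 13 (6E)-2,2,6-trimethyl-7-[(3R)-3-methyl-3-(triethylsilyloxy)pent-4-en-1-yl]-8-[(trimethylsilyl)methyl]nona-6,8-dien-1-ol, via bis(silylmethyl) carbinol 12 (not isolated)
Conditions: Me3SiCH2MgCl (excess), CeCl3, THF, −78 °C to rt; then SiO2, CH2Cl2, rt
Reagents that add atoms: (trimethylsilyl)methylmagnesium chloride, C[Si](C)(C)C[Mg]Cl
Why: Double 1,2-addition of the non-basic organocerium reagent to the hindered ester followed by Peterson elimination of the bis(β-silyl) carbinol on silica is a known route from esters to 2-substituted allylsilanes and should give the 2-(silylmethyl)diene without touching the tetrasubstituted alkene.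

Step 8
Reactants: 13 dienol
Product: 14 (6E)-2,2,6-trimethyl-7-[(3R)-3-methyl-3-(triethylsilyloxy)pent-4-en-1-yl]-8-[(trimethylsilyl)methyl]nona-6,8-dienal
Conditions: Dess–Martin periodinane, NaHCO3, CH2Cl2, 0 °C to rt
Reagents that add atoms: none
Why: Buffered Dess–Martin oxidation should convert the neopentyl primary alcohol into the non-enolisable aldehyde under neutral conditions that spare the acid-sensitive allylsilane.

Step 9
Reactants: 14 aldehyde
Product: 15 (3E,9E)-5,5,9-trimethyl-10-[(3R)-3-methyl-3-(triethylsilyloxy)pent-4-en-1-yl]-11-[(trimethylsilyl)methyl]dodeca-3,9,11-trien-2-one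
Conditions: (MeO)2P(O)CH2C(O)CH3, Ba(OH)2·8H2O, THF/H2O, rt
Reagents that add atoms: dimethyl (2-oxopropyl)phosphonate, COP(=O)(CC(C)=O)OC
Why: Horner–Wadsworth–Emmons olefination with the stabilised keto phosphonate under mild Ba(OH)2 conditions should give the (E)-enone even from the hindered aldehyde.

Step 10
Reactants: 15 trienone
Product: 16 1-[(13R)-13-(triethylsilyloxy)-17-(trimethylsilyl)labda-8,14-dien-6α-yl]ethan-1-one (5α-H, 10β-methyl)
Conditions: B-(o-tolyl)oxazaborolidine from the α,α-diphenylprolinol enantiomer that gives the drawn configuration, Tf2NH (20 mol% each), CH2Cl2, −40 to 0 °C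
Reagents that add atoms: none
Why: The cationic oxazaborolidine binds the methyl ketone and lowers the enone LUMO, so that the C7=C8–C9=C10 diene adds to the C5=C6 dienophile in a concerted, asynchronous intramolecular Diels–Alder reaction (type 1, 1,7,9-decatriene), the closest precedent being oxazaborolidinium-catalysed enantioselective intramolecular Diels–Alder cyclisations of trienals and intermolecular ones of enones. Ring B closes by the [4+2] bond pair C6–C7/C5–C10, and ring A closes in fused mode because C5–C10 joins the two ends of the C1–C4 tether (chair-like tether). The endo orientation of the activated acetyl group places H5 endo and C4 exo, and because the tether occupies the outside position of C10 (methyl inside) this gives the trans ring fusion (10β-methyl, 5α-H). C6 follows stereospecifically from the (E)-enone (acetyl cis to H5, that is 6α and equatorial). The absolute sense at C5, C6 and C10 is set by the catalyst, which shields one enone face; the C13 centre is too remote to interfere, and a wrong-face adduct would be a separable diastereomer. The step needs endo over exo and high facial selectivity, secured by Lewis-acid activation, the fixed (E,E) geometry of both partners and the gem-dimethyl group that biases the tether towards the reactive conformer; the allylsilane should survive because no free protic acid is present.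

Step 11
Reactants: 16 cycloadduct
Product: 17 1-[(13R)-13-(triethylsilyloxy)labda-8(17),14-dien-6α-yl]ethan-1-one (9α-H)
Conditions: CF3CO2H (1.5 equiv), CH2Cl2, −20 °C
Reagents that add atoms: none
Why: Protodesilylation of the allylsilane (SE2′) should deliver the proton to C9 from the α face, axial and anti to the 10β-methyl group, which sets the 9α-H (9β side chain) centre and moves the alkene to the exocyclic C8=C17 position.

Step 12
Reactants: 17 ketone
Product: 19 (13R)-8α,17-epoxy-13-(triethylsilyloxy)labd-14-en-6α-yl acetate, via epoxy ketone 18 (not isolated)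
Conditions: mCPBA (excess), Na2HPO4, CH2Cl2, 0 °C to rt
Reagents that add atoms: 3-chloroperbenzoic acid, OOC(=O)c1cccc(Cl)c1
Why: Prilezhaev epoxidation should attack the 1,1-disubstituted exocyclic alkene fast and from the less hindered α face (opposite the axial C10 methyl) to set C8, after which Baeyer–Villiger oxidation of the methyl ketone by the excess peracid should occur with migration of the secondary C6 and retention of its configuration, the inductively deactivated, hindered vinyl group reacting more slowly.

Step 13
Reactants: 19 epoxy acetate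
Product: 20 (13R)-13-(triethylsilyloxy)labd-14-ene-6α,8α-diol
Conditions: LiAlH4, THF, 0 °C to reflux
Reagents that add atoms: none
Why: LiAlH4 should open the spiro epoxide at its primary carbon C17 to give the 8α-tertiary alcohol with the 8β-methyl group and at the same time cleave the acetate to the 6α-alcohol, the silyl ether being stable to hydride.

Step 14
Reactants: 20 silyl ether diol
Product: 21 (13R)-labd-14-ene-6α,8α,13-triol
Conditions: TBAF, THF, rt to 50 °C
Reagents that add atoms: none
Why: Fluoride-mediated desilylation should free the tertiary C13 alcohol without affecting the other hydroxyl groups.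

Step 15
Reactants: 21 triol; 22 angelic acid
Product: 23 (13R)-8α,13-dihydroxylabd-14-en-6α-yl (2Z)-2-methylbut-2-enoate (target)
Conditions: 22, 2,4,6-trichlorobenzoyl chloride, Et3N, toluene, rt; then 21, toluene, 80 °C
Reagents that add atoms: none
Why: Mixed-anhydride (Yamaguchi-type) esterification run without nucleophilic catalyst should acylate only the secondary 6α-hydroxyl, the two tertiary alcohols being inert, and is known to transfer the angeloyl group without Z-to-E isomerisation.

**Compound list**

1 | (R)-(−)-linalool | C=C[C@](C)(O)CCC=C(C)C | starting material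
2 | (5R)-5-ethenyl-5-methyloxolan-2-ol | C=C[C@@]1(C)CCC(O)O1 | intermediate
3 | (3R)-5-iodo-3-methylpent-1-en-3-yl formate | C=C[C@](C)(OC=O)CCI | intermediate (not isolated)
4 | (3R)-5-iodo-3-methylpent-1-en-3-ol | C=C[C@](C)(O)CCI | intermediate
5 | triethyl{[(3R)-5-iodo-3-methylpent-1-en-3-yl]oxy}silane | C=C[C@](C)(O[Si](CC)(CC)CC)CCI | intermediate
6 | methyl acetoacetate | COC(=O)CC(C)=O | starting material
7 | methyl (5R)-2-acetyl-5-methyl-5-(triethylsilyloxy)hept-6-enoate | C=C[C@](C)(O[Si](CC)(CC)CC)CCC(C(C)=O)C(=O)OC | intermediate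
8 | methyl (2E)-2-[(3R)-3-methyl-3-(triethylsilyloxy)pent-4-en-1-yl]-3-(trifluoromethylsulfonyloxy)but-2-enoate | C=C[C@](C)(O[Si](CC)(CC)CC)CC/C(C(=O)OC)=C(/C)OS(=O)(=O)C(F)(F)F | intermediate
9 | 2,2-dimethylpent-4-en-1-ol | C=CCC(C)(C)CO | starting material
10 | 9-[5-(9-borabicyclo[3.3.1]nonan-9-yloxy)-4,4-dimethylpentyl]-9-borabicyclo[3.3.1]nonane | CC(C)(COB1C2CCCC1CCC2)CCCB1C2CCCC1CCC2 | intermediate (not isolated)
11 | methyl (2E)-8-hydroxy-3,7,7-trimethyl-2-[(3R)-3-methyl-3-(triethylsilyloxy)pent-4-en-1-yl]oct-2-enoate | C=C[C@](C)(O[Si](CC)(CC)CC)CC/C(C(=O)OC)=C(/C)CCCC(C)(C)CO | intermediate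
12 | bis(silylmethyl) carbinol from double addition to the ester of 11 | C=C[C@](C)(O[Si](CC)(CC)CC)CC/C(=C(/C)CCCC(C)(C)CO)C(O)(C[Si](C)(C)C)C[Si](C)(C)C | intermediate (not isolated)
13 | (6E)-2,2,6-trimethyl-7-[(3R)-3-methyl-3-(triethylsilyloxy)pent-4-en-1-yl]-8-[(trimethylsilyl)methyl]nona-6,8-dien-1-ol | C=C[C@](C)(O[Si](CC)(CC)CC)CC/C(=C(/C)CCCC(C)(C)CO)C(=C)C[Si](C)(C)C | intermediate
14 | (6E)-2,2,6-trimethyl-7-[(3R)-3-methyl-3-(triethylsilyloxy)pent-4-en-1-yl]-8-[(trimethylsilyl)methyl]nona-6,8-dienal | C=C[C@](C)(O[Si](CC)(CC)CC)CC/C(=C(/C)CCCC(C)(C)C=O)C(=C)C[Si](C)(C)C | intermediate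
15 | (3E,9E)-5,5,9-trimethyl-10-[(3R)-3-methyl-3-(triethylsilyloxy)pent-4-en-1-yl]-11-[(trimethylsilyl)methyl]dodeca-3,9,11-trien-2-one | C=C[C@](C)(O[Si](CC)(CC)CC)CC/C(=C(/C)CCCC(C)(C)/C=C/C(C)=O)C(=C)C[Si](C)(C)C | intermediate
16 | 1-[(13R)-13-(triethylsilyloxy)-17-(trimethylsilyl)labda-8,14-dien-6α-yl]ethan-1-one | C=C[C@](C)(O[Si](CC)(CC)CC)CCC1=C(C[Si](C)(C)C)C[C@H](C(C)=O)[C@H]2C(C)(C)CCC[C@]12C | intermediate
17 | 1-[(13R)-13-(triethylsilyloxy)labda-8(17),14-dien-6α-yl]ethan-1-one | C=C[C@](C)(O[Si](CC)(CC)CC)CC[C@H]1C(=C)C[C@H](C(C)=O)[C@H]2C(C)(C)CCC[C@]12C | intermediate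
18 | 1-[(13R)-8α,17-epoxy-13-(triethylsilyloxy)labd-14-en-6α-yl]ethan-1-one | C=C[C@](C)(O[Si](CC)(CC)CC)CC[C@H]1[C@@]3(CO3)C[C@H](C(C)=O)[C@H]2C(C)(C)CCC[C@]12C | intermediate (not isolated)
19 | (13R)-8α,17-epoxy-13-(triethylsilyloxy)labd-14-en-6α-yl acetate | C=C[C@](C)(O[Si](CC)(CC)CC)CC[C@H]1[C@@]3(CO3)C[C@H](OC(C)=O)[C@H]2C(C)(C)CCC[C@]12C | intermediate
20 | (13R)-13-(triethylsilyloxy)labd-14-ene-6α,8α-diol | C=C[C@](C)(O[Si](CC)(CC)CC)CC[C@H]1[C@](C)(O)C[C@H](O)[C@H]2C(C)(C)CCC[C@]12C | intermediate
21 | (13R)-labd-14-ene-6α,8α,13-triol | C=C[C@](C)(O)CC[C@H]1[C@](C)(O)C[C@H](O)[C@H]2C(C)(C)CCC[C@]12C | intermediate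
22 | angelic acid, (2Z)-2-methylbut-2-enoic acid | C/C=C(/C)C(=O)O | starting material
23 | (13R)-8α,13-dihydroxylabd-14-en-6α-yl (2Z)-2-methylbut-2-enoate | C=C[C@](C)(O)CC[C@@H]1[C@@]2(C)CCCC(C)(C)[C@@H]2[C@@H](OC(=O)/C(C)=C\C)C[C@@]1(C)O | target

Total steps: 15. Longest linear sequence: 15 steps, from (R)-linalool 1.

**Steps most likely to fail, with fallbacks**

Step 10. The hindered, twisted tetrasubstituted diene may react too slowly with the catalyst-bound enone, or facial discrimination may be poor. The fallback replaces catalyst control by auxiliary control. From aldehyde 14, a Horner–Wadsworth–Emmons reaction with (4S)-4-benzyl-3-[(diethoxyphosphoryl)acetyl]-1,3-oxazolidin-2-one (LiCl, iPr2NEt, MeCN) should give the (E)-trienimide F1. Me2AlCl (CH2Cl2, −30 °C) should then drive the cycloaddition through the chelated s-cis imide, the benzyl group shielding the C6 Re face, to the endo imide adduct F2. Transamidation (MeONHMe·HCl, Me3Al) to the Weinreb amide F3 and addition of MeMgBr bring the route back at ketone 16.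

Step 12. The Baeyer–Villiger migration at the hindered ketone may be slow enough for the peracid to begin over-oxidising the C14 vinyl group. The fallback separates the two oxidations. From ketone 17, bis(trimethylsilyl) peroxide with catalytic Me3SiOTf (CH2Cl2, −40 °C), an oxidant that cannot epoxidise, should give the 6α-acetate F4. One equivalent of mCPBA (NaHCO3, 0 °C) then epoxidises only the exocyclic alkene and returns the route at 19.

Step 5. Erosion of enolate geometry would give the (Z)-triflate, which after coupling places the tether on the inside of the diene and leads to the wrong ring fusion. The fallback uses amine-mediated sulfonylation instead of biphasic triflation. From keto ester 7, TsCl with N-methylimidazole and Et3N (non-chelating, E-selective) should give the (E)-enol tosylate F5. Coupling of F5 with borane 10 (Pd(OAc)2, SPhos, K3PO4) returns the route at 11.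

**Further compounds**

F1 | step 10 | (4S)-4-benzyl-3-{(2E,8E)-4,4,8-trimethyl-9-[(3R)-3-methyl-3-(triethylsilyloxy)pent-4-en-1-yl]-10-[(trimethylsilyl)methyl]undeca-2,8,10-trienoyl}-1,3-oxazolidin-2-one | C=C[C@](C)(O[Si](CC)(CC)CC)CC/C(=C(/C)CCCC(C)(C)/C=C/C(=O)N1[C@@H](Cc2ccccc2)COC1=O)C(=C)C[Si](C)(C)C
F2 | step 10 | (4S)-4-benzyl-3-{[(13R)-13-(triethylsilyloxy)-17-(trimethylsilyl)labda-8,14-dien-6α-yl]carbonyl}-1,3-oxazolidin-2-one | C=C[C@](C)(O[Si](CC)(CC)CC)CCC1=C(C[Si](C)(C)C)C[C@H](C(=O)N3[C@@H](Cc4ccccc4)COC3=O)[C@H]2C(C)(C)CCC[C@]12C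
F3 | step 10 | (13R)-N-methoxy-N-methyl-13-(triethylsilyloxy)-17-(trimethylsilyl)labda-8,14-diene-6α-carboxamide | C=C[C@](C)(O[Si](CC)(CC)CC)CCC1=C(C[Si](C)(C)C)C[C@H](C(=O)N(C)OC)[C@H]2C(C)(C)CCC[C@]12C
F4 | step 12 | (13R)-13-(triethylsilyloxy)labda-8(17),14-dien-6α-yl acetate | C=C[C@](C)(O[Si](CC)(CC)CC)CC[C@H]1C(=C)C[C@H](OC(C)=O)[C@H]2C(C)(C)CCC[C@]12C
F5 | step 5 | methyl (2E)-2-[(3R)-3-methyl-3-(triethylsilyloxy)pent-4-en-1-yl]-3-(4-methylphenylsulfonyloxy)but-2-enoate | C=C[C@](C)(O[Si](CC)(CC)CC)CC/C(C(=O)OC)=C(/C)OS(=O)(=O)c1ccc(C)cc1
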